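**Retrosynthetic overview**
1. Ring A, the only ring, is numbered C1' (stereocentre), C2' (C–CH3), C3' (=CH), C4', C5' (CH2), C6' (CMe2). The ester C–O bond is cut last (alpha-linolenic acid + C20 alcohol), so the skipped Z,Z,Z-triene meets no organometal, borane or diimide.
2. C1'–H and the C2'=C3' alkene arise together from a 3'-hydroxy-1'(2')-ene by Mitsunobu hydrazination and retro-ene loss of N2. This transfers chirality 1,3 from an easily set carbinol (CBS reduction of the 3'-enone) to the hindered C1' next to quaternary C6'.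
3. The C1'–side-chain bond comes from Stork–Danheiser addition of a C11 alkyllithium (geraniol plus one carbon) to the vinylogous ester of 2,4,4-trimethylcyclohexane-1,3-dione.
4. Ring A is formed first and in one operation. A Michael–Claisen [3+3] annulation of 2-methylpentan-3-one with methyl acrylate makes C5'–C6' and C2'–C3'.
5. Enabling feature: all ring substituents sit on the triad C2'–C1'–C6', whose outer carbons are both alpha to C1'. C3'–C4'–C5' is a bare three-carbon chain, and C3' is allylic (1,3) to C1'. With C1' and C3' raised to carbonyls, ring A is simply ethyl isopropyl ketone plus acrylate.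

Key step: step 1

Assumption: the ring stereocentre is read from the SMILES as S (priorities C2' > C6' > side-chain CH2 > H).

**Step 1**
Reactants: 1 2-methylpentan-3-one; 2 methyl acrylate
Product: 4 2,4,4-trimethylcyclohexane-1,3-dione, via keto ester 3 (not isolated)
Conditions: KOt-Bu (1.2 equiv), THF, 0 °C, slow addition of 2, then rt; 1 M HCl
Reagents that add atoms: none
Why: Under equilibrating KOt-Bu the isopropyl-side enolate of 1 adds through its tertiary carbon to the beta-carbon of 2 (C5'–C6' bond, quaternary C6'), proton exchange in keto ester 3 then gives the ethyl-side enolate, whose carbon attacks the ester carbonyl and expels methoxide (C2'–C3' bond), and the dione leaves the equilibria as its potassium enolate, in which C2'=C3' is already an enolate double bond. The closest known reaction type is the consecutive Michael–Claisen [3+3] synthesis of cyclohexane-1,3-diones from enolisable ketones and acrylates, which is established for isopropyl ketones. Ring A closes by a 6-(enolexo)-exo-trig Dieckmann-type acylation. No lasting stereocentre is formed, because C2' of 4 lies between two carbonyls and is enolised; the stereocentre of the target is set later from the C3' carbonyl that this step installs. The selectivity needed is the orientation of the partners: the reverse pairing (Michael addition at the ethyl CH2, acylation at the isopropyl CH) can only end in a 2,2-disubstituted dione that has no acidic hydrogen between its carbonyls and is reopened by alkoxide, whereas 4 is removed irreversibly by deprotonation, and slow addition of 2 to a slight excess of 1 holds back double Michael addition and acrylate oligomerisation. In one operation two acyclic bulk chemicals should give all nine carbons of ring A, the quaternary carbon, the three methyl groups in their final places and two differentiated carbonyls, C1' as the docking point for the side chain and C3' as the handle that later fixes both the alkene position and the configuration.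

**Step 2**
Reactants: 4 2,4,4-trimethylcyclohexane-1,3-dione
Product: 5 3-isobutoxy-2,6,6-trimethylcyclohex-2-en-1-one
Conditions: i-BuOH, p-TsOH (cat.), toluene, reflux, Dean–Stark
Reagents that add atoms: isobutanol CC(C)CO
Why: Acid-catalysed enol etherification of a cyclic 1,3-dione under thermodynamic control should place the alkoxy group on the unhindered C3' oxygen, remote from the gem-dimethyl carbon, and leave the C1' carbonyl free; no stereocentre is formed.

**Step 3**
Reactants: 6 geraniol
Product: 7 geranyl tert-butyldiphenylsilyl ether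
Conditions: TBDPSCl, imidazole, CH2Cl2, 0 °C to rt
Reagents that add atoms: tert-butyldiphenylsilyl chloride CC(C)(C)[Si](Cl)(c1ccccc1)c1ccccc1
Why: Standard silylation of a primary allylic alcohol gives an ether that tolerates SeO2, ylide, borane, t-BuLi and brief dilute acid.

**Step 4**
Reactants: 7 geranyl tert-butyldiphenylsilyl ether
Product: 8 (2E,6E)-8-(tert-butyldiphenylsilyloxy)-2,6-dimethylocta-2,6-dien-1-ol
Conditions: SeO2 (cat.), t-BuOOH, salicylic acid (cat.), CH2Cl2, 0 °C to rt
Reagents that add atoms: tert-butyl hydroperoxide CC(C)(C)OO (oxygen passed on through selenium dioxide O=[Se]=O)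
Why: Catalytic SeO2 allylic oxidation (ene reaction, then [2,3]-sigmatropic shift) attacks the more electron-rich terminal isopropylidene at its E-methyl group and so should give the E-allylic alcohol, and any over-oxidised material is aldehyde 9 and converges in step 5.

**Step 5**
Reactants: 8 (2E,6E)-8-(tert-butyldiphenylsilyloxy)-2,6-dimethylocta-2,6-dien-1-ol
Product: 9 (2E,6E)-8-(tert-butyldiphenylsilyloxy)-2,6-dimethylocta-2,6-dienal
Conditions: MnO2, CH2Cl2, rt
Reagents that add atoms: none
Why: MnO2 oxidises allylic alcohols selectively to enals without touching the silyl ether or the alkene geometry.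

**Step 6**
Reactants: 9 (2E,6E)-8-(tert-butyldiphenylsilyloxy)-2,6-dimethylocta-2,6-dienal
Product: 10 (2E,6E)-1-(tert-butyldiphenylsilyloxy)-3,7-dimethylnona-2,6,8-triene
Conditions: Ph3PCH3Br, n-BuLi, THF, −78 to 0 °C
Reagents that add atoms: methyltriphenylphosphonium bromide C[P+](c1ccccc1)(c1ccccc1)c1ccccc1.[Br-]
Why: Wittig methylenation of an enal adds the one missing chain carbon and leaves the existing E-trisubstituted alkenes unchanged.

**Step 7**
Reactants: 10 (2E,6E)-1-(tert-butyldiphenylsilyloxy)-3,7-dimethylnona-2,6,8-triene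
Product: 12 (3E,7E)-9-(tert-butyldiphenylsilyloxy)-3,7-dimethylnona-3,7-dien-1-ol, via B-alkyl-9-BBN adduct 11 (not isolated)
Conditions: 9-BBN, THF, 0 °C to rt; then NaOH, H2O2, 0 °C
Reagents that add atoms: hydrogen peroxide OO
Why: Hydroboration–oxidation with the bulky 9-BBN should take only the monosubstituted vinyl terminus (anti-Markovnikov) and leave both trisubstituted alkenes untouched.

**Step 8**
Reactants: 12 (3E,7E)-9-(tert-butyldiphenylsilyloxy)-3,7-dimethylnona-3,7-dien-1-ol
Product: 13 (2E,6E)-1-(tert-butyldiphenylsilyloxy)-9-iodo-3,7-dimethylnona-2,6-diene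
Conditions: I2, PPh3, imidazole, CH2Cl2, 0 °C
Reagents that add atoms: iodine II
Why: Appel-type iodination converts the primary alcohol by SN2 displacement of the oxyphosphonium group under neutral conditions.

**Step 9**
Reactants: 13 (2E,6E)-1-(tert-butyldiphenylsilyloxy)-9-iodo-3,7-dimethylnona-2,6-diene; 5 3-isobutoxy-2,6,6-trimethylcyclohex-2-en-1-one
Product: 16 3-[(3E,7E)-9-(tert-butyldiphenylsilyloxy)-3,7-dimethylnona-3,7-dienyl]-2,4,4-trimethylcyclohex-2-en-1-one, via alkyllithium 14 (not isolated), via lithium alkoxide 15 (not isolated)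
Conditions: t-BuLi (2.1 equiv), Et2O–pentane, −78 °C; 5, THF, −78 to 0 °C; then 1 M HCl, THF, 0 °C to rt
Reagents that add atoms: water O
Why: Stork–Danheiser sequence in which iodine–lithium exchange gives a primary alkyllithium that adds 1,2 to the C1' carbonyl of 5 (no alpha-hydrogen on the quaternary flank), and mild acid ionises the tertiary allylic alcohol and hydrolyses the enol ether, so the carbonyl ends at C3' and the chain at C1'.

**Step 10**
Reactants: 16 3-[(3E,7E)-9-(tert-butyldiphenylsilyloxy)-3,7-dimethylnona-3,7-dienyl]-2,4,4-trimethylcyclohex-2-en-1-one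
Product: 17 (1R)-3-[(3E,7E)-9-(tert-butyldiphenylsilyloxy)-3,7-dimethylnona-3,7-dienyl]-2,4,4-trimethylcyclohex-2-en-1-ol
Conditions: (S)-Me-CBS oxazaborolidine (20 mol %), catecholborane, toluene, −78 °C; then H2O
Reagents that add atoms: none
Why: In this Corey–Bakshi–Shibata reduction the fully substituted alkene flank acts as the large group and C4'H2 as the small one, so the (S)-catalyst should give the (R)-carbinol, and catecholborane at −78 °C leaves the trisubstituted alkenes alone.

**Step 11**
Reactants: 17 (1R)-3-[(3E,7E)-9-(tert-butyldiphenylsilyloxy)-3,7-dimethylnona-3,7-dienyl]-2,4,4-trimethylcyclohex-2-en-1-ol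
Product: 20 tert-butyldiphenylsilyl ether of (2E,6E)-3,7-dimethyl-9-[(1S)-2,6,6-trimethylcyclohex-2-en-1-yl]nona-2,6-dien-1-ol, via sulfonylhydrazine 18 (not isolated), via allylic diazene 19 (not isolated)
Conditions: PPh3, DEAD, 2-nitrobenzenesulfonylhydrazide (NBSH), THF, −30 °C; then rt
Reagents that add atoms: none
Why: In this Myers reductive allylic transposition the Mitsunobu displacement by NBSH inverts C3', loss of 2-nitrobenzenesulfinic acid on warming gives the monoalkyl diazene, and its concerted retro-ene loss of N2 delivers hydrogen suprafacially to C1' on the face opposite to the former hydroxyl, which sets C1' as S and places the alkene at C2'=C3' only.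

**Step 12**
Reactants: 20 tert-butyldiphenylsilyl ether of the C20 alcohol
Product: 21 (2E,6E)-3,7-dimethyl-9-[(1S)-2,6,6-trimethylcyclohex-2-en-1-yl]nona-2,6-dien-1-ol
Conditions: TBAF, THF, 0 °C to rt
Reagents that add atoms: none
Why: Fluoride desilylation is selective for the Si–O bond, and C1' carries no acidifying group, so its configuration is safe.

**Step 13**
Reactants: 21 (2E,6E)-3,7-dimethyl-9-[(1S)-2,6,6-trimethylcyclohex-2-en-1-yl]nona-2,6-dien-1-ol; 22 alpha-linolenic acid
Product: 23 target ester CNP0115076.1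
Conditions: DCC, DMAP (cat.), CH2Cl2, 0 °C to rt, argon, dark
Reagents that add atoms: none
Why: Steglich esterification joins the primary allylic alcohol and the acid under neutral conditions that neither isomerise the skipped Z,Z,Z-triene nor ionise the allylic C–O bond.

**Compound list**
1 | 2-methylpentan-3-one | CCC(=O)C(C)C | starting material
2 | methyl acrylate | C=CC(=O)OC | starting material
3 | methyl 4,4-dimethyl-5-oxoheptanoate | CCC(=O)C(C)(C)CCC(=O)OC | intermediate
4 | 2,4,4-trimethylcyclohexane-1,3-dione | CC1C(=O)CCC(C)(C)C1=O | intermediate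
5 | 3-isobutoxy-2,6,6-trimethylcyclohex-2-en-1-one | CC1=C(OCC(C)C)CCC(C)(C)C1=O | intermediate
6 | geraniol | OC/C=C(\C)CCC=C(C)C | starting material
7 | geranyl tert-butyldiphenylsilyl ether | CC(C)(C)[Si](c1ccccc1)(c1ccccc1)OC/C=C(\C)CCC=C(C)C | intermediate
8 | (2E,6E)-8-(tert-butyldiphenylsilyloxy)-2,6-dimethylocta-2,6-dien-1-ol | CC(C)(C)[Si](c1ccccc1)(c1ccccc1)OC/C=C(\C)CC/C=C(\C)CO | intermediate
9 | (2E,6E)-8-(tert-butyldiphenylsilyloxy)-2,6-dimethylocta-2,6-dienal | CC(C)(C)[Si](c1ccccc1)(c1ccccc1)OC/C=C(\C)CC/C=C(\C)C=O | intermediate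
10 | (2E,6E)-1-(tert-butyldiphenylsilyloxy)-3,7-dimethylnona-2,6,8-triene | CC(C)(C)[Si](c1ccccc1)(c1ccccc1)OC/C=C(\C)CC/C=C(\C)C=C | intermediate
11 | B-[(3E,7E)-9-(tert-butyldiphenylsilyloxy)-3,7-dimethylnona-3,7-dienyl]-9-borabicyclo[3.3.1]nonane | CC(C)(C)[Si](c1ccccc1)(c1ccccc1)OC/C=C(\C)CC/C=C(\C)CCB1C2CCCC1CCC2 | intermediate
12 | (3E,7E)-9-(tert-butyldiphenylsilyloxy)-3,7-dimethylnona-3,7-dien-1-ol | CC(C)(C)[Si](c1ccccc1)(c1ccccc1)OC/C=C(\C)CC/C=C(\C)CCO | intermediate
13 | (2E,6E)-1-(tert-butyldiphenylsilyloxy)-9-iodo-3,7-dimethylnona-2,6-diene | CC(C)(C)[Si](c1ccccc1)(c1ccccc1)OC/C=C(\C)CC/C=C(\C)CCI | intermediate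
14 | (3E,7E)-9-(tert-butyldiphenylsilyloxy)-3,7-dimethylnona-3,7-dienyllithium | CC(C)(C)[Si](c1ccccc1)(c1ccccc1)OC/C=C(\C)CC/C=C(\C)CC[Li] | intermediate
15 | lithium 1-[(3E,7E)-9-(tert-butyldiphenylsilyloxy)-3,7-dimethylnona-3,7-dienyl]-3-isobutoxy-2,6,6-trimethylcyclohex-2-en-1-olate (racemic) | CC(C)(C)[Si](c1ccccc1)(c1ccccc1)OC/C=C(\C)CC/C=C(\C)CCC1(O[Li])C(C)=C(OCC(C)C)CCC1(C)C | intermediate
16 | 3-[(3E,7E)-9-(tert-butyldiphenylsilyloxy)-3,7-dimethylnona-3,7-dienyl]-2,4,4-trimethylcyclohex-2-en-1-one | CC(C)(C)[Si](c1ccccc1)(c1ccccc1)OC/C=C(\C)CC/C=C(\C)CCC1=C(C)C(=O)CCC1(C)C | intermediate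
17 | (1R)-3-[(3E,7E)-9-(tert-butyldiphenylsilyloxy)-3,7-dimethylnona-3,7-dienyl]-2,4,4-trimethylcyclohex-2-en-1-ol | CC(C)(C)[Si](c1ccccc1)(c1ccccc1)OC/C=C(\C)CC/C=C(\C)CCC1=C(C)[C@H](O)CCC1(C)C | intermediate
18 | N-[(1S)-3-alkyl-2,4,4-trimethylcyclohex-2-en-1-yl]-2-nitrobenzenesulfonohydrazide (alkyl = chain of 16) | CC(C)(C)[Si](c1ccccc1)(c1ccccc1)OC/C=C(\C)CC/C=C(\C)CCC1=C(C)[C@@H](N(N)S(=O)(=O)c2ccccc2[N+](=O)[O-])CCC1(C)C | intermediate
19 | (1S)-3-alkyl-2,4,4-trimethylcyclohex-2-en-1-yldiazene (alkyl = chain of 16) | CC(C)(C)[Si](c1ccccc1)(c1ccccc1)OC/C=C(\C)CC/C=C(\C)CCC1=C(C)[C@@H](N=N)CCC1(C)C | intermediate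
20 | tert-butyldiphenylsilyl ether of (2E,6E)-3,7-dimethyl-9-[(1S)-2,6,6-trimethylcyclohex-2-en-1-yl]nona-2,6-dien-1-ol | CC(C)(C)[Si](c1ccccc1)(c1ccccc1)OC/C=C(\C)CC/C=C(\C)CC[C@@H]1C(C)=CCCC1(C)C | intermediate
21 | (2E,6E)-3,7-dimethyl-9-[(1S)-2,6,6-trimethylcyclohex-2-en-1-yl]nona-2,6-dien-1-ol | OC/C=C(\C)CC/C=C(\C)CC[C@@H]1C(C)=CCCC1(C)C | intermediate
22 | alpha-linolenic acid, (9Z,12Z,15Z)-octadeca-9,12,15-trienoic acid | CC/C=C\C/C=C\C/C=C\CCCCCCCC(=O)O | starting material
23 | CNP0115076.1, the (9Z,12Z,15Z)-octadeca-9,12,15-trienoate of 21 | CC/C=C\C/C=C\C/C=C\CCCCCCCC(=O)OC/C=C(\C)CC/C=C(\C)CC[C@@H]1C(C)=CCCC1(C)C | target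

**Total step count:** 13
**Longest linear sequence:** 11 steps (steps 3 to 13, from geraniol)

**Three steps most likely to fail**

**Step 11.**
- *Risk:* The phosphonium-activated allylic alcohol carries a highly substituted alkene. It may ionise or eliminate faster than it is displaced, which would erode the inversion or drain material into a ring diene.
- *Fallback:* It sets out from 17 and comes back at 20.
  - Alcohol 17 is formylated (HCO2H, DCC, DMAP, CH2Cl2) to the allylic formate F1.
  - F1 is then treated with Pd(acac)2 and PBu3 in THF.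
  - In this palladium-catalysed formate hydrogenolysis, zerovalent palladium ionises the C3'–O bond anti.
  - CO2 is lost, and hydride passes from palladium to the more substituted allyl terminus C1' on the face opposite to the former oxygen.
  - This should give the same S configuration and the same C2'=C3' alkene.

**Step 1.**
- *Risk:* Michael addition through the ethyl-side enolate and oligomerisation of the acrylate may consume material before ring closure.
- *Fallback:* It sets out from 2 and comes back at 4.
  - Acrylate 2 is combined under KOt-Bu with commercial 3-methylbutan-2-one. Its only acylation site is a methyl group, so the orientation question disappears.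
  - By way of methyl 4,4-dimethyl-5-oxohexanoate F2, the same two ring bonds form in one operation and give 4,4-dimethylcyclohexane-1,3-dione F3.
  - C-Methylation of F3 between the carbonyls (MeI, K2CO3, acetone) then leads to 4.

**Step 9.**
- *Risk:* 1,2-Addition to the hindered, electron-rich C1' carbonyl may be sluggish, so gamma-deprotonation of 5 or decay of the alkyllithium competes.
- *Fallback:* It sets out from 5 and 14 and comes back at 20. The C1'–chain bond is made by a stereospecific allylic substitution instead of a carbonyl addition.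
  - Enol ether 5 is reduced (LiAlH4, Et2O, 0 °C) to 3-isobutoxy-2,6,6-trimethylcyclohex-2-en-1-ol F4.
  - Dilute HCl converts F4 into 2,4,4-trimethylcyclohex-2-en-1-one F5.
  - CBS reduction with the (R)-catalyst and catecholborane gives (S)-2,4,4-trimethylcyclohex-2-en-1-ol F6.
  - Acylation with picolinic acid (DCC, DMAP) gives the (S)-allylic picolinate F7.
  - Alkyllithium 14 is transmetalated with MgBr2·OEt2 and CuBr·SMe2 to the alkylcopper reagent F8.
  - F8 should attack F7 in an anti-SN2' sense at C1', opposite to the chelating leaving group. This sets S at C1' and leaves the alkene at C2'=C3'.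

**Further compounds**
F1 | step 11 | (1R)-3-[(3E,7E)-9-(tert-butyldiphenylsilyloxy)-3,7-dimethylnona-3,7-dienyl]-2,4,4-trimethylcyclohex-2-en-1-yl formate | CC(C)(C)[Si](c1ccccc1)(c1ccccc1)OC/C=C(\C)CC/C=C(\C)CCC1=C(C)[C@H](OC=O)CCC1(C)C
F2 | step 1 | methyl 4,4-dimethyl-5-oxohexanoate | CC(=O)C(C)(C)CCC(=O)OC
F3 | step 1 | 4,4-dimethylcyclohexane-1,3-dione | CC1(C)CCC(=O)CC1=O
F4 | step 9 | 3-isobutoxy-2,6,6-trimethylcyclohex-2-en-1-ol | CC1=C(OCC(C)C)CCC(C)(C)C1O
F5 | step 9 | 2,4,4-trimethylcyclohex-2-en-1-one | CC1=CC(C)(C)CCC1=O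
F6 | step 9 | (S)-2,4,4-trimethylcyclohex-2-en-1-ol | CC1=CC(C)(C)CC[C@@H]1O
F7 | step 9 | (S)-2,4,4-trimethylcyclohex-2-en-1-yl picolinate | CC1=CC(C)(C)CC[C@@H]1OC(=O)c1ccccn1
F8 | step 9 | (3E,7E)-9-(tert-butyldiphenylsilyloxy)-3,7-dimethylnona-3,7-dienylcopper | CC(C)(C)[Si](c1ccccc1)(c1ccccc1)OC/C=C(\C)CC/C=C(\C)CC[Cu]
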